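**The product.** The target forms from starting material as the solid substrate dissolves, and passes on into isomer of the product A.

solid substrate 0.023 M; time 80 s

    solid substrate ⇌ starting material, rate k1*(cs1 - [starting material]) while solid is left; crystals form when [starting material] > cs1 (cs1 = 18 mM, k1 = 0.022 s⁻¹)
    target ⇌ isomer of the product A (K2 = 1.4, k2 = 0.016 s⁻¹)
    isomer of the product A ⇌ isomer of the product B (K3 = 0.61, k3 = 7.0 × 10⁻⁴ s⁻¹)
    isomer of the product B ⇌ starting material (k4 = 0.021 s⁻¹)
    starting material ⇌ target (K5 = 2.6, k5 = 0.36 s⁻¹)

- solid, in amounts per volume of the solution: solid substrate
- at the start none of the solid substrate is in solution
- starting material means what is dissolved; the solid is not counted in it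
- run time (flask): 80 s

* the target standing at 80 s, as a percentage of the solid substrate charged
* concentration of starting material in solution at 80 s, in percent of saturation

**Quick group.** Starting material and target relax with a half-life of 1.39 s, and isomer of the product B and starting material, by their own step, with 10.2 s. Both are short against the run of 80 s. So I treat the three as one group, in which the target holds 44.7%. With isomer of the product A balanced in, its share is 27.5%. The direct link between the isomers makes no difference to the target at 80 s.

**Two times.** The exchange with isomer of the product A relaxes in a slow time of 53.8 s, longer than either half-life above. The solid delivers at most 0.396 mM s⁻¹, so it needs at least 58.1 s, which is shorter than the run. Taking that time and steady delivery, 51.0 s is the mean age: the time dissolved material has on average spent in solution, the run less half of the dissolving time.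

**My reckoning.** The mean age over the slow time is 0.948. The target's share of what has dissolved slides from the first share towards the second by the exponential of minus that ratio, giving 34.2% for a charge taken as dissolved by then. Starting material stands 2.6 times below the target, which gives 16.8% of saturation. This dissolving time is a lower bound, so in this flask the mean age leans long and the reckoned share leans low.

**Forecast.** The forecast, higher than my reckoning, gave 40% (36% to 44%) and 19% (16% to 23%), holding that “The fast starting material–target step sets their ratio”.

**The result.** The flask gives 37.0% and 18.1%, so my share stands 2.8 percentage points low. The solid substrate stands at 0% of its charge then, against 38.5% at 40.0 s. A neighbour flask charged with 0.0092 M has a shortest dissolving time of 23.2 s. Its mean age at the same reading is 68.4 s, older than in the first flask, and the same slide gives 32.3%. That flask stands at 31.4%.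

The constants used here were drawn at random within sensible limits; the flask was simulated.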